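Cedar is the run to read first. We compare two extreme flasks. In the sequential extreme, reagent finishes the starting material before touching first product, so double product comes only from the excess over one equivalent. In the cooperative extreme, first product takes reagent at once, so double product is half the equivalents. The ratio of the two addition rates, the selectivity factor, places a flask between them.

common to all: starting material 0.069 M

| flask | reagent | remark | time |
|---|---|---|---|
| ash | 1.3 equiv | run made earlier |  |
| cedar | 4.7 equiv | run made earlier |  |
| violet | 1.00 equiv |  | 5.0 d |
| blue | 1.20 equiv |  | 5.0 d |
| ochre | 3.00 equiv |  | 5.0 d |

- ash (time / d: double product / %): 0.417: 18; 0.625: 17; 1.04: 14; 1.67: 14; 3.00: 6; 5.00: 7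
- cedar (time / d: double product / %): 0.417: 76; 0.625: 76; 1.04: 61; 1.67: 45; 3.00: 30; 5.00: 22

(each reading ± 1.5 percentage points)

- a reading or a percentage of double product counts all its forms, free or not

- how much double product is there at the end, in percent of the starting material charged: for each flask in turn (violet, blue, ochre)

Cedar holds more than two equivalents, so both extremes make double product from all its starting material. Its last reading therefore gives the kept share, the reading at 5.00 d per double product made: 22.0 %. Ash tests the extremes. Its 7 % divided by the kept share gives 31.8 % made, a rough reading given the scatter of 1.5 percentage points. The sequential extreme allows 30.0 % and the cooperative one 65.0 %. The figure for ash lies nearer the first, but it borrows its share from cedar, which holds more reagent than ash. A smaller share in ash would mean more made, so this places ash only loosely.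

Our reckoning follows. Ochre has more than two equivalents, so it should end near 22.0 %. Blue has a sequential amount of 20.0 %, which gives 4.40 % if we take the sequential end as a working guess. Violet's sequential amount is zero and its cooperative one gives 11.0 %, so on the same guess we expect it low in that range.

The forecast gives 1.5 %, 4 % and 24 %, on this ground: “The second addition therefore seems to use mainly the reagent left after the first”. It stands above us on ochre and below us on blue.

    starting material → decomposition product (k = 2.10 × 10⁻⁷ s⁻¹)
    reagent + double product ⇌ idle adduct, settled at all times (K = 6.10 M⁻¹)
    starting material + reagent → first product + released group (k = 0.00110 M⁻¹ s⁻¹)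
    reagent + first product → double product + released group (k = 3.70 × 10⁻⁴ M⁻¹ s⁻¹)
    double product ⇌ isomer of the product (K = 7.50, k = 1.50 × 10⁻⁵ s⁻¹)

The flasks end at 2.54 %, 3.86 % and 16.4 %. Ochre holds starting material 0 %, first product 0 % and isomer of the product 83.5 %, so its kept share is 16.4 %, lower than cedar's 22.0 %, with idle adduct 4.70 % counted in that double product. In blue the kept share gives 4.40 % against 3.86 %, yet blue's isomer of the product stands at 28.4 %, more than its sequential amount of 20.0 %, with starting material still at 10.9 %.

Readings and results are calculated from invented constants; noise was put on by code.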